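# Synthesis plan for 2β-acetoxylabda-8(17),13E-dien-15-oic acid (24)

Labdane numbering is used throughout; compound numbers are those of the steps below.

## The problem

Target 24 is a normal-series labdane. It is a trans-fused decalin (ring A: C1–C5, C10; ring B: C5–C10) with a gem-dimethyl group at C4, an angular methyl group on the quaternary C10, an exocyclic C8=C17 alkene, an (E)-3-methylpent-2-enoic acid chain on C9 and an acetate on C2. The descriptors read 2R,5S,9S,10S: H-5 is α, the C10 methyl β, the C9 chain β (equatorial), and the C2 acetate β, hence axial and syn to both the C10 methyl and the 4β-methyl group. Only C5 and C10 need outside control. Once the trans ring fusion exists, the axial C10 methyl screens the β face at C9 and, with the axial C4 methyl, the β face at C2, so hydrogen delivered from the α face should set both remaining centres. The exocyclic alkene migrates into the ring under acid, the acetate survives neither organometallic reagents nor saponification, and the trisubstituted enoic acid needs defined E geometry and must be freed without loss of the acetate. The acid-promoted ring construction therefore belongs early and the acetate last. C9 is flanked by the quaternary C10 and by C8, so the C9–C11 bond is best made by addition to a C9 carbonyl. The enabling feature is the C5–C10 bond with C9 beside it: C9, C10 and C5 are the carbonyl, α- and β-carbons of 2-methylcyclohex-2-enone. C4 with its two methyl groups is a tertiary cation position, and the C2 oxygen sits where a vinyl chloride terminator would place it.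

## Retrosynthesis

**Acetate (C2–O acyl bond).** Acid 24 is traced to hydroxy acid 22. Acetylation is placed last because no earlier intermediate tolerates an acetate. The mixed anhydride 23 that forms at the carboxyl group is hydrolysed on work-up. The forward step must acylate a hindered axial alcohol.

**Enoate (C14–C15 and C13–C16).** Acid 22 comes from methyl ester 21, and 21 from terminal alkyne 19 by syn-methylalumination and acylation. This cut is preferred to a Horner–Wadsworth–Emmons olefination of a C13 methyl ketone, which gives E/Z mixtures, because carbometalation fixes the 13E geometry by mechanism. The precursor 19 carries only an alkyne in the chain. The forward reaction must tolerate a free hydroxyl group and the 1,1-disubstituted ring alkene.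

**Silyl groups.** Alkyne 19 comes from the doubly silylated 18 by one fluoride treatment; nothing else changes.

**C9–H and the alkene position.** The exocyclic alkene with H-9 in 18 is traced to primary allylic chloride 17 by reductive allylic transposition, and 17 to tertiary allylic alcohol 16 by an SNi' rearrangement. A Wittig methylenation of a C8 ketone would be the neighbouring cut, but the ring B chemistry places the carbonyl at C9, not C8. The transposition moves the functionality and creates C9 in one operation. The forward reduction must deliver hydride to C9 and from the α face.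

**C9–C11.** Alcohol 16 is cut to exocyclic enone 12 and the four-carbon bromide 13, used as Grignard reagent 14 and organocerium reagent 15. A silylalkyne chain is commercial and inert to the next three steps, which an enoate would not be. The forward step needs 1,2- over 1,4-addition at a hindered carbonyl.

**C8=C17.** Enone 12 comes from ketone 9 by α-methylenation; C8 is the only enolisable position.

**C2–H and protection.** Silyl ether 9 comes from hydroxy ketone 8, and 8 from dione 7 by selective reduction. The forward step must discriminate the C2 from the C9 carbonyl and deliver hydride from the α face.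

**C3–C4 (ring A).** Dione 7 is opened to monocyclic chloro-diene 6: the C4 cation from the isopropenyl group is captured by the 2-chloroallyl group. Against a Robinson-type closure, this cut places the ring A oxygen at C2 and builds the gem-dimethyl carbon in the same step. The precursor has one ring and two stereocentres.

**C4–C5 and C1–C10 (key disconnection).** Ketone 6 is cut to 2-methylcyclohex-2-en-1-one 3, isopropenylmagnesium bromide 2 and 2,3-dichloropropene 4, through magnesium enolate 5. Both stereocentres, one of them quaternary, and the complete carbon set of ring A arise in one flask from commodity reagents. The forward reaction needs catalyst control at C5 and anti alkylation at C10.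

**Grignard reagent.** Reagent 2 is made from 2-bromopropene 1 in a weakly coordinating ether suited to the copper step.

## Roads not taken

**Alternative 1: intramolecular Diels–Alder reaction.** The cut runs through C5–C10 and C8–C9. The open-chain trienal (5R,2E,8E,10E)-5-(tert-butyldimethylsilyloxy)-12-(4-methoxybenzyloxy)-3,7,7-trimethyldodeca-2,8,10-trienal A1 would cyclise under Me2AlCl to the trans-decalin aldehyde A2.

- Merits: both rings and four stereocentres (C5, C8, C9, C10) form at once. C17 is already on C8 and a carbon substituent already on C9 with the right orientation, so no carbonyl transposition is needed. In ring-building economy this road is better than the chosen one.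
- Weak points: the dienophile is a β,β-disubstituted enal that must form the quaternary C10, and its partner C5 is attached to the quaternary C4, so the C5–C10 bond forms between two congested carbons. A1 is a long linear compound whose single stereocentre must be made enantioselectively. In A2 the C2 oxygen is α (equatorial), epimeric with the axial acetate of 24, so an oxidation–reduction pair would be needed. The C6=C7 alkene, the C17 ether and the aldehyde each need further steps.
- Comparison: the chosen plan offers a three-step entry to the bicyclic core and a C2 ketone that reduces directly to the required axial alcohol.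

**Alternative 2: acyl radical cascade.** The cuts are C1–C2 and C9–C10. With Bu3SnH/AIBN, the Se-phenyl selenoester A3 (isopropenyl on C5, tributylstannylmethyl on C8, complete side chain) would give a C2 acyl radical. This radical would close ring A onto the isopropenyl terminus; the resulting C10 radical would close ring B at C9 and expel the stannyl radical to leave C8=C17. The product would be methyl 2-oxolabda-8(17),13E-dien-15-oate A4.

- Merits: both rings, the quaternary centre, the exocyclic alkene and the side chain arrive together. A4 is about three steps from 24 and has the same useful C2 ketone. If the cascade worked, this would be the shortest route.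
- Weak points: two successive 6-endo closures are needed, the second by a tertiary radical onto a substituted alkene carbon, in competition with 5-exo closure and premature reduction. C10 and C9 are set irreversibly with only C5 to guide them. The enoate is itself a radical acceptor. A3 needs a geometrically defined allylstannane and a gem-dimethyl group next to a stereocentre, which makes its preparation long.
- Comparison: the chosen plan is longer after the key step, but each bond is made by a polar reaction with an identifiable source of selectivity.

**Alternative 3: cyclobutane fragmentation with cation–olefin closure.** The cut is C3–C4, as in the chosen plan, but the C4 cation comes from the chiral pool. (1R,5R)-Verbenone A5 would be elaborated to cyclobutyl ketone A6, which carries the C10 allyl and methyl groups and the C9 acetate arm. BF3·OEt2 in acetic acid would cleave the C7–C4 bond next to the C8 carbonyl, and the allyl group would trap the cation, with acetate entering at C2, to give keto ester A7.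

- Merits: absolute configuration is guaranteed by the starting material. The carbonyl ends at C8, ideal for Wittig methylenation with C9 under thermodynamic control. The C2 oxygen arrives already acetylated. In these three respects the road is as good as or better than the chosen one.
- Weak points: a monosubstituted alkene is a poor terminator that passes through a secondary C2 cation. The acetate in A7 is α (equatorial), so it must be removed, the alcohol inverted and the acetate put back. The side chain must then be built from an ester in the presence of that acetate. C9 and C10 have to be installed on the bicyclic scaffold first.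
- Comparison: the chosen plan uses a chlorine-stabilised terminator that gives the C2 ketone regiospecifically, reduces it to the axial alcohol, and reaches the decalin in three steps.

Key step: step 2

Remarks on the chemistry:
- The C2 acetate of 24 is read as β (2R), axial and cis to the C10 methyl group.
- The antipode of the ferrocenyl diphosphine that gives the (3S) adduct is to be identified in a first run; both antipodes are commercial.

## Route

Step 1
Reactants: 1 2-bromopropene
Product: 2 isopropenylmagnesium bromide (titrated solution)
Conditions: Mg, I2 (cat.), 2-methyltetrahydrofuran, 40 °C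
Reagents that add atoms: magnesium, [Mg]
Why: Grignard formation by insertion of magnesium into the alkenyl C–Br bond; the weakly donating ether is chosen so that the solution can be used directly in the copper-catalysed step.

Step 2
Reactants: 3 2-methylcyclohex-2-en-1-one; 2 isopropenylmagnesium bromide; 4 2,3-dichloroprop-1-ene
Product: 6 (2S,3S)-2-(2-chloroprop-2-en-1-yl)-2-methyl-3-(prop-1-en-2-yl)cyclohexan-1-one, via bromomagnesium enolate 5 (not isolated)
Conditions: CuBr·SMe2 (5 mol%), Josiphos-type 1-[2-(dicyclohexylphosphino)ferrocenyl]ethyldiphenylphosphine (6 mol%, the enantiomer that gives the (3S) adduct), t-BuOMe, −78 °C, slow addition of 2; then DMPU, Bu4NI (20 mol%), 4, −78 → 0 °C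
Reagents that add atoms: none
Why: Transmetalation of 2 to the monovalent copper–diphosphine complex gives a chiral alkenylcopper species that binds the enone, adds at C5 and reductively eliminates to form C4–C5, releasing the tetrasubstituted enolate 5, whose regiochemistry is fixed because no proton source is present. The closest known reaction type is the copper/ferrocenyl diphosphine-catalysed conjugate addition of Grignard reagents to 2-methylcycloalkenones with alkylation of the magnesium enolate by allylic or benzylic halides in DMPU; alkenyl Grignard reagents are the least explored nucleophiles of this family, so ligand and addition rate must be tuned to outrun uncatalysed 1,2-addition. No ring closes in this step. C5 is set by the catalyst alone, since the enone has no stereocentre. C10 is set by the substrate: in 5 the isopropenyl group sits pseudoaxial to avoid allylic strain with the C10 methyl, and the allylic halide, activated as the iodide formed in the flask, enters axially on the opposite face, giving the trans arrangement of isopropenyl and chloroallyl groups that becomes the trans ring fusion. The step needs C- over O-alkylation and reaction at C10 only; a soft allylic electrophile, the aprotic medium and a product without an acidic hydrogen at C10 secure both.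

Step 3
Reactants: 6 (2S,3S)-2-(2-chloroprop-2-en-1-yl)-2-methyl-3-(prop-1-en-2-yl)cyclohexan-1-one
Product: 7 (4aS,8aS)-5,5,8a-trimethyloctahydronaphthalene-1,7-dione (trans-4,4,10-trimethyldecalin-2,9-dione)
Conditions: 90% aq. HCO2H, 60 °C
Reagents that add atoms: water, O
Why: Lansbury chloro-olefin annulation: protonation of the isopropenyl group gives the tertiary C4 cation, the 2-chloroallyl group attacks through its CH2 terminus (6-endo closure, C3–C4) because chlorine stabilises the developing C2 cation, and hydrolysis of that cation in the wet acid gives the C2 ketone; the trans fusion follows from the trans arrangement in 6 and no new stereocentre forms.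

Step 4
Reactants: 7 (4aS,8aS)-5,5,8a-trimethyloctahydronaphthalene-1,7-dione
Product: 8 (4aS,7R,8aS)-7-hydroxy-5,5,8a-trimethyloctahydronaphthalen-1(2H)-one (2β-hydroxy-9-ketone)
Conditions: LiBH(s-Bu)3 (L-Selectride, 1.05 equiv), THF, −78 °C; then H2O
Reagents that add atoms: none
Why: Chemo- and stereoselective reduction with a bulky trialkylborohydride: the C2 carbonyl, flanked by two methylene groups, should react before the C9 carbonyl next to the quaternary C10, and hydride comes along the equatorial path from the α face because the axial C10 and C4 methyl groups close the β face, which sets C2 as the axial 2β-alcohol.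

Step 5
Reactants: 8 (4aS,7R,8aS)-7-hydroxy-5,5,8a-trimethyloctahydronaphthalen-1(2H)-one
Product: 9 (4aS,7R,8aS)-5,5,8a-trimethyl-7-(triethylsilyloxy)octahydronaphthalen-1(2H)-one
Conditions: Et3SiOTf, 2,6-lutidine, CH2Cl2, 0 °C → rt
Reagents that add atoms: triethylsilyl trifluoromethanesulfonate, CC[Si](CC)(CC)OS(=O)(=O)C(F)(F)F
Why: Silylation of a hindered secondary alcohol with a silyl triflate; the small triethylsilyl group is chosen because the hydroxyl group lies between two syn-axial methyl groups.

Step 6
Reactants: 9 (4aS,7R,8aS)-5,5,8a-trimethyl-7-(triethylsilyloxy)octahydronaphthalen-1(2H)-one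
Product: 12 (4aS,7R,8aS)-5,5,8a-trimethyl-2-methylidene-7-(triethylsilyloxy)octahydronaphthalen-1(2H)-one (8(17)-en-9-one), via Mannich base 10 (not isolated), via methiodide 11 (not isolated)
Conditions: LiN(i-Pr)2, THF, −78 °C; CH2=NMe2+ I−, −78 °C → rt; MeI, rt; aq. NaHCO3, CH2Cl2, rt
Reagents that add atoms: N,N-dimethylmethyleneiminium iodide (Eschenmoser's salt), C=[N+](C)C.[I-]
Why: α-Methylenation by Mannich reaction of the lithium enolate, N-methylation and β-elimination of trimethylamine; C8 is the only enolisable position because C10 is quaternary.

Step 7
Reactants: 12 (4aS,7R,8aS)-5,5,8a-trimethyl-2-methylidene-7-(triethylsilyloxy)octahydronaphthalen-1(2H)-one; 13 (4-bromobut-1-yn-1-yl)trimethylsilane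
Product: 16 2β-(triethylsilyloxy)-14-(trimethylsilyl)-15,16-dinorlabd-8(17)-en-13-yn-9-ol (9-hydroxyl β and chain α expected), via Grignard reagent 14 (not isolated), via organocerium reagent 15 (not isolated)
Conditions: 13, Mg, THF, rt; anhydrous CeCl3, THF, −78 °C; then 12, −78 → −40 °C; aq. NH4Cl
Reagents that add atoms: none
Why: Imamoto-type 1,2-addition of an organocerium reagent to a hindered conjugated ketone; the oxophilic reagent favours carbonyl over conjugate addition, and attack anti to the axial C10 methyl should give mainly the 9β-alcohol, a centre that is erased in step 8.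

Step 8
Reactants: 16 2β-(triethylsilyloxy)-14-(trimethylsilyl)-15,16-dinorlabd-8(17)-en-13-yn-9-ol
Product: 17 17-chloro-2β-(triethylsilyloxy)-14-(trimethylsilyl)-15,16-dinorlabd-8-en-13-yne
Conditions: SOCl2, pyridine, Et2O, −20 → 0 °C
Reagents that add atoms: thionyl chloride, O=S(Cl)Cl
Why: Allylic rearrangement of a tertiary allylic alcohol with thionyl chloride (SNi'/SN2' collapse of the chlorosulfite): chloride enters at the unhindered C17 terminus and the tetrasubstituted C8=C9 alkene forms.

Step 9
Reactants: 17 17-chloro-2β-(triethylsilyloxy)-14-(trimethylsilyl)-15,16-dinorlabd-8-en-13-yne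
Product: 18 2β-(triethylsilyloxy)-14-(trimethylsilyl)-15,16-dinorlabd-8(17)-en-13-yne (H-9 α)
Conditions: Pd(OAc)2 (5 mol%), PBu3 (20 mol%), HCO2NH4 (3 equiv), 1,4-dioxane, 90 °C
Reagents that add atoms: none
Why: Tsuji–Mandai formate hydrogenolysis: zerovalent palladium ionises the allylic chloride, the palladium formate loses CO2 and hydride passes to the more substituted allyl terminus C9, giving the exocyclic alkene; palladium and hydride stay on the α face, away from the axial C10 methyl, so C9 is set with H α and the chain β (equatorial).

Step 10
Reactants: 18 2β-(triethylsilyloxy)-14-(trimethylsilyl)-15,16-dinorlabd-8(17)-en-13-yne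
Product: 19 15,16-dinorlabd-8(17)-en-13-yn-2β-ol
Conditions: Bu4NF, THF, 50 °C
Reagents that add atoms: none
Why: Fluoride cleaves the O–Si and the C(sp)–Si bond in one operation (global desilylation); no other group present is fluoride-sensitive.

Step 11
Reactants: 19 15,16-dinorlabd-8(17)-en-13-yn-2β-ol
Product: 21 methyl 2β-hydroxylabda-8(17),13E-dien-15-oate, via alkenylalane 20 (not isolated)
Conditions: AlMe3 (3.5 equiv), Cp2ZrCl2 (0.3 equiv), CH2Cl2, 0 °C → rt; then ClCO2Me, 0 °C → rt; aq. Rochelle salt
Reagents that add atoms: trimethylaluminium, C[Al](C)C; methyl chloroformate, COC(=O)Cl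
Why: Negishi zirconium-catalysed carboalumination: methyl and aluminium add syn across the terminal alkyne with methyl at C13, and the alkenylalane is acylated with retention, which fixes the 13E geometry; the hydroxyl group travels as its aluminium alkoxide and the 1,1-disubstituted ring alkene does not react.

Step 12
Reactants: 21 methyl 2β-hydroxylabda-8(17),13E-dien-15-oate
Product: 22 2β-hydroxylabda-8(17),13E-dien-15-oic acid
Conditions: LiOH, THF/MeOH/H2O, 50 °C; then 1 M HCl, 0 °C, to pH 3
Reagents that add atoms: lithium hydroxide, [Li+].[OH-]
Why: Saponification of the conjugated methyl ester, placed before acetylation because the acetate would not survive it; any carbonate formed on the C2 oxygen in step 11 is cleaved here as well.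

Step 13
Reactants: 22 2β-hydroxylabda-8(17),13E-dien-15-oic acid
Product: 24 2β-acetoxylabda-8(17),13E-dien-15-oic acid, via mixed anhydride 23 (not isolated)
Conditions: Ac2O, pyridine, DMAP, 40 °C; then H2O, THF, rt
Reagents that add atoms: acetic anhydride, CC(=O)OC(C)=O
Why: DMAP-catalysed acetylation of the hindered axial alcohol; the carboxyl group is converted into mixed anhydride 23, which is hydrolysed selectively on aqueous work-up and returns the free acid without loss of the secondary acetate.

## Compound list

1 | 2-bromopropene | C=C(C)Br | starting material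
2 | isopropenylmagnesium bromide | C=C(C)[Mg]Br | intermediate
3 | 2-methylcyclohex-2-en-1-one | CC1=CCCCC1=O | starting material
4 | 2,3-dichloroprop-1-ene | C=C(Cl)CCl | starting material
5 | bromomagnesium (S)-2-methyl-3-(prop-1-en-2-yl)cyclohex-1-en-1-olate | CC1=C(O[Mg]Br)CCC[C@H]1C(C)=C | intermediate
6 | (2S,3S)-2-(2-chloroprop-2-en-1-yl)-2-methyl-3-(prop-1-en-2-yl)cyclohexan-1-one | O=C1CCC[C@@H](C(C)=C)[C@]1(C)CC(Cl)=C | intermediate
7 | (4aS,8aS)-5,5,8a-trimethyloctahydronaphthalene-1,7-dione | O=C1CCC[C@H]2C(C)(C)CC(=O)C[C@]12C | intermediate
8 | (4aS,7R,8aS)-7-hydroxy-5,5,8a-trimethyloctahydronaphthalen-1(2H)-one | O=C1CCC[C@H]2C(C)(C)C[C@@H](O)C[C@]12C | intermediate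
9 | (4aS,7R,8aS)-5,5,8a-trimethyl-7-(triethylsilyloxy)octahydronaphthalen-1(2H)-one | O=C1CCC[C@H]2C(C)(C)C[C@@H](O[Si](CC)(CC)CC)C[C@]12C | intermediate
10 | Mannich base, 2-(dimethylaminomethyl) derivative of 9 (C8 epimers) | CN(C)CC1CC[C@H]2C(C)(C)C[C@@H](O[Si](CC)(CC)CC)C[C@]2(C)C1=O | intermediate
11 | methiodide of 10 (C8 epimers) | C[N+](C)(C)CC1CC[C@H]2C(C)(C)C[C@@H](O[Si](CC)(CC)CC)C[C@]2(C)C1=O.[I-] | intermediate
12 | (4aS,7R,8aS)-5,5,8a-trimethyl-2-methylidene-7-(triethylsilyloxy)octahydronaphthalen-1(2H)-one | C=C1CC[C@H]2C(C)(C)C[C@@H](O[Si](CC)(CC)CC)C[C@]2(C)C1=O | intermediate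
13 | (4-bromobut-1-yn-1-yl)trimethylsilane | C[Si](C)(C)C#CCCBr | starting material
14 | [4-(trimethylsilyl)but-3-yn-1-yl]magnesium bromide | C[Si](C)(C)C#CCC[Mg]Br | intermediate
15 | dichloro[4-(trimethylsilyl)but-3-yn-1-yl]cerium | C[Si](C)(C)C#CCC[Ce](Cl)Cl | intermediate
16 | 2β-(triethylsilyloxy)-14-(trimethylsilyl)-15,16-dinorlabd-8(17)-en-13-yn-9-ol (9-OH β, chain α shown; either epimer serves) | C=C1CC[C@H]2C(C)(C)C[C@@H](O[Si](CC)(CC)CC)C[C@]2(C)[C@]1(O)CCC#C[Si](C)(C)C | intermediate
17 | 17-chloro-2β-(triethylsilyloxy)-14-(trimethylsilyl)-15,16-dinorlabd-8-en-13-yne | ClCC1=C(CCC#C[Si](C)(C)C)[C@@]2(C)C[C@H](O[Si](CC)(CC)CC)CC(C)(C)[C@@H]2CC1 | intermediate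
18 | 2β-(triethylsilyloxy)-14-(trimethylsilyl)-15,16-dinorlabd-8(17)-en-13-yne (H-5 α, H-9 α, CH3-10 β) | C=C1CC[C@H]2C(C)(C)C[C@@H](O[Si](CC)(CC)CC)C[C@]2(C)[C@H]1CCC#C[Si](C)(C)C | intermediate
19 | 15,16-dinorlabd-8(17)-en-13-yn-2β-ol | C=C1CC[C@H]2C(C)(C)C[C@@H](O)C[C@]2(C)[C@H]1CCC#C | intermediate
20 | (13E)-alkenyl(dimethyl)alane, O2-dimethylaluminium alkoxide | C=C1CC[C@H]2C(C)(C)C[C@@H](O[Al](C)C)C[C@]2(C)[C@H]1CC/C(C)=C/[Al](C)C | intermediate
21 | methyl 2β-hydroxylabda-8(17),13E-dien-15-oate | C=C1CC[C@H]2C(C)(C)C[C@@H](O)C[C@]2(C)[C@H]1CC/C(C)=C/C(=O)OC | intermediate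
22 | 2β-hydroxylabda-8(17),13E-dien-15-oic acid | C=C1CC[C@H]2C(C)(C)C[C@@H](O)C[C@]2(C)[C@H]1CC/C(C)=C/C(=O)O | intermediate
23 | acetic 2β-acetoxylabda-8(17),13E-dien-15-oic anhydride | C=C1CC[C@H]2C(C)(C)C[C@@H](OC(C)=O)C[C@]2(C)[C@H]1CC/C(C)=C/C(=O)OC(C)=O | intermediate
24 | 2β-acetoxylabda-8(17),13E-dien-15-oic acid, (2R,5S,9S,10S) | C=C1CC[C@H]2C(C)(C)C[C@@H](OC(C)=O)C[C@]2(C)[C@H]1CC/C(C)=C/C(=O)O | target

## Step count and least certain steps

Total: 13 steps. Longest linear sequence: 13 steps (1 → 24), or 12 from enone 3. Bromide 13 is purchased.

**Step 2 (key step).**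
- Most likely to go wrong: loss of enantiocontrol and conversion in the copper-catalysed transfer of an alkenyl group (background 1,2-addition, slow transmetalation of sp2 groups), and sluggish alkylation of the magnesium enolate with proton transfer as the consequence.
- Fallback: separate the two events and change the metal. From 3, copper-catalysed addition (copper thiophene-2-carboxylate, chiral phosphoramidite ligand, Et2O, −30 °C) of dimethyl(prop-1-en-2-yl)alane F1, made from 2 and Me2AlCl, is followed by a quench with acetic anhydride. Alanes are the nucleophile class for which copper-catalysed alkenyl transfer is best documented. This should give (S)-2-methyl-3-(prop-1-en-2-yl)cyclohex-1-en-1-yl acetate F2. MeLi (2 equiv, THF) then unmasks the regiodefined enolate, which is alkylated with 2-chloro-3-iodoprop-1-ene F3 (from 4 and NaI in acetone) to return to 6.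

**Step 3.**
- Most likely to go wrong: proton loss from the C4 cation towards C5 before ring closure (isopropenyl–isopropylidene equilibration), which would erode the C5 configuration and open paths to cis-fused or five-membered products.
- Fallback: generate the cation once, aprotically and cold. From 6, dry HCl (CH2Cl2, −40 °C) should give tertiary chloride (2S,3R)-2-(2-chloroprop-2-en-1-yl)-3-(2-chloropropan-2-yl)-2-methylcyclohexan-1-one F4. SnCl4 (CH2Cl2, −78 °C) ionises it, and closure with chloride return should give (4aS,8aS)-7,7-dichloro-5,5,8a-trimethyloctahydronaphthalen-1(2H)-one F5. Hydrolysis (AgNO3, aqueous acetone) returns to 7.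

**Step 7.**
- Most likely to go wrong: conjugate addition at the exposed exocyclic methylene in competition with attack on the crowded C9 carbonyl, or self-condensation of enone 12 before it reacts.
- Fallback: make the C9–C11 bond on a vinylogous ester and let a carbonyl transposition deliver C17. From 9, formylation (HCO2Et, NaH) should give hydroxymethylene ketone F6, and i-BuOH/TsOH (benzene, reflux) isobutoxymethylene ketone F7. Addition of 15 and acidic work-up (Stork–Danheiser-type transposition) should give 2β-(triethylsilyloxy)-14-(trimethylsilyl)-15,16-dinorlabd-8-en-13-yn-17-al F8. NaBH4/CeCl3 should give the 17-ol F9, and MsCl, LiCl, 2,4,6-collidine (DMF, 0 °C) the chloride 17.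

**Step 8.**
- Most likely to go wrong: ionisation of the tertiary chlorosulfite without chloride return, leading to elimination to conjugated dienes, or formation of unrearranged tertiary chloride.
- Fallback: ionise a carbonate with palladium instead. From 16, n-BuLi then ClCO2Me (THF, −78 → 0 °C) should give the tertiary allylic methyl carbonate F10. Under the conditions of step 9 it forms the same allylpalladium formate and should give 18 directly.

**Step 9.**
- Most likely to go wrong: hydride delivery to C17 instead of the fully substituted C9, insufficient facial selectivity at C9, or semi-reduction of the silylalkyne by palladium hydride.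
- Fallback: a palladium-free SE2' protonation. From 17, Bu3SnLi (THF, −78 °C) should give the 17-(tributylstannyl) compound F11. Protodestannylation with CF3CO2H (1 equiv, CH2Cl2, −78 °C) places the proton on C9 from the α face and moves the alkene to C8=C17, returning to 18.

## Further compounds

F1 | step 2 | dimethyl(prop-1-en-2-yl)alane | C=C(C)[Al](C)C
F2 | step 2 | (S)-2-methyl-3-(prop-1-en-2-yl)cyclohex-1-en-1-yl acetate | CC1=C(OC(C)=O)CCC[C@H]1C(C)=C
F3 | step 2 | 2-chloro-3-iodoprop-1-ene | C=C(Cl)CI
F4 | step 3 | (2S,3R)-2-(2-chloroprop-2-en-1-yl)-3-(2-chloropropan-2-yl)-2-methylcyclohexan-1-one | O=C1CCC[C@@H](C(C)(C)Cl)[C@]1(C)CC(Cl)=C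
F5 | step 3 | (4aS,8aS)-7,7-dichloro-5,5,8a-trimethyloctahydronaphthalen-1(2H)-one | O=C1CCC[C@H]2C(C)(C)CC(Cl)(Cl)C[C@]12C
F6 | step 7 | (Z)-2-(hydroxymethylidene) derivative of 9 | O/C=C1/CC[C@H]2C(C)(C)C[C@@H](O[Si](CC)(CC)CC)C[C@]2(C)C1=O
F7 | step 7 | (E)-2-(isobutoxymethylidene) derivative of 9 | CC(C)CO\C=C1/CC[C@H]2C(C)(C)C[C@@H](O[Si](CC)(CC)CC)C[C@]2(C)C1=O
F8 | step 7 | 2β-(triethylsilyloxy)-14-(trimethylsilyl)-15,16-dinorlabd-8-en-13-yn-17-al | O=CC1=C(CCC#C[Si](C)(C)C)[C@@]2(C)C[C@H](O[Si](CC)(CC)CC)CC(C)(C)[C@@H]2CC1
F9 | step 7 | 2β-(triethylsilyloxy)-14-(trimethylsilyl)-15,16-dinorlabd-8-en-13-yn-17-ol | OCC1=C(CCC#C[Si](C)(C)C)[C@@]2(C)C[C@H](O[Si](CC)(CC)CC)CC(C)(C)[C@@H]2CC1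
F10 | step 8 | methyl carbonate of 16 | C=C1CC[C@H]2C(C)(C)C[C@@H](O[Si](CC)(CC)CC)C[C@]2(C)[C@]1(OC(=O)OC)CCC#C[Si](C)(C)C
F11 | step 9 | 17-(tributylstannyl)-2β-(triethylsilyloxy)-14-(trimethylsilyl)-15,16-dinorlabd-8-en-13-yne | CCCC[Sn](CCCC)(CCCC)CC1=C(CCC#C[Si](C)(C)C)[C@@]2(C)C[C@H](O[Si](CC)(CC)CC)CC(C)(C)[C@@H]2CC1
A1 | alternative 1 | (5R,2E,8E,10E)-5-(tert-butyldimethylsilyloxy)-12-(4-methoxybenzyloxy)-3,7,7-trimethyldodeca-2,8,10-trienal | O=C/C=C(\C)C[C@@H](O[Si](C)(C)C(C)(C)C)CC(C)(C)/C=C/C=C/COCc1ccc(OC)cc1
A2 | alternative 1 | 2α-(tert-butyldimethylsilyloxy)-17-(4-methoxybenzyloxy)-4,4,10-trimethyl-trans-decal-6-ene-9-carbaldehyde (labdane numbering) | COc1ccc(COC[C@H]2C=C[C@H]3C(C)(C)C[C@H](O[Si](C)(C)C(C)(C)C)C[C@]3(C)[C@H]2C=O)cc1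
A3 | alternative 2 | methyl (2E,6Z,10R)-3,11,11-trimethyl-13-oxo-13-(phenylselanyl)-10-(prop-1-en-2-yl)-7-[(tributylstannyl)methyl]trideca-2,6-dienoate | O=C(CC(C)(C)[C@@H](C(C)=C)CC/C(C[Sn](CCCC)(CCCC)CCCC)=C/CC/C(C)=C/C(=O)OC)[Se]c1ccccc1
A4 | alternative 2 | methyl 2-oxolabda-8(17),13E-dien-15-oate | C=C1CC[C@H]2C(C)(C)CC(=O)C[C@]2(C)[C@H]1CC/C(C)=C/C(=O)OC
A5 | alternative 3 | (1R,5R)-verbenone | CC1=CC(=O)[C@@H]2C[C@H]1C2(C)C
A6 | alternative 3 | methyl 2-[4-allyl-4,6,6-trimethyl-2-oxobicyclo[3.1.1]heptan-3-yl]acetate | O=C1[C@H](CC(=O)OC)[C@@](C)(CC=C)[C@H]2C[C@@H]1C2(C)C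
A7 | alternative 3 | methyl 2α-acetoxy-8-oxo-13,14,15,16,17-pentanorlabdan-12-oate | O=C1CC[C@H]2C(C)(C)C[C@H](OC(C)=O)C[C@]2(C)[C@H]1CC(=O)OC
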